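The rate constants were chosen freely.

The ratio of the rate constants for left-handed and right-handed substrate, 70.6 at 5 °C, was where I began with these two flasks. In each, partner from the dissolving solid reagent reacts with a racemate on the single-handed catalyst.

| setting | beta | alpha |
|---|---|---|
| left-handed substrate | 0.10 M | 0.10 M |
| solid reagent | 0.120 M | 0.120 M |
| catalyst | 5.7 mM | 5.7 mM |
| right-handed substrate | 0.10 M | 0.10 M |
| temperature | 20 °C | 5 °C |
| time | 3.0 min | 3.0 min |

    partner + catalyst + left-handed substrate → catalyst + left-handed product (k1 = 120 L² mol⁻² s⁻¹, Ea1 = 37.0 kJ mol⁻¹)
    partner + catalyst + right-handed substrate → catalyst + right-handed product (k2 = 1.7 L² mol⁻² s⁻¹, Ea2 = 38.0 kJ mol⁻¹)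
    partner ⇌ dormant form (K3 = 0.46, k3 = 0.086 s⁻¹, Ea3 = 79.0 kJ mol⁻¹, ΔH3 = 7.00 kJ mol⁻¹)
    solid reagent ⇌ partner, rate k4*(cs4 - [partner]) while solid is left; crystals form when [partner] > cs4 (cs4 = 8.8 mM, k4 = 0.069 s⁻¹)
    (constants at 5 °C)

- catalyst is single-handed; left-handed substrate and right-handed substrate are mirror images of each other, charged as a racemate, each of them at the stated concentration
- solid, in amounts per volume of the solution: solid reagent
- the constants hold at 5 °C; other temperatures follow from the activation energies and enthalpies
- at the start none of the solid reagent is in solution

- the flask that comes out highest in amount of left-handed product, in percent of the left-handed substrate and right-handed substrate together charged, or "all alike" when all lie within 1.5 percentage points (beta / alpha / all alike)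
- left-handed product at the end, in percent of the left-handed substrate and right-handed substrate together charged, beta
- left-handed product at the end, in percent of the left-handed substrate and right-handed substrate together charged, alpha

The rule of thumb at the bench was that a kinetic resolution stops at half of the racemate, with left-handed substrate consumed and right-handed substrate untouched. I worked with fractions left, each of its own charge: x for the left-handed substrate and z for the right-handed. Both product-forming steps carry partner and catalyst, so at fixed temperature the two decays run on one shared clock, however the partner varies. Hence ln x = s ln z, where s, the selectivity factor, is the ratio of the two rate constants at that temperature, 69.0 in beta and 70.6 in alpha.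

The ratio of the two product-forming rates is s x/z, which falls to one at x = z/s. In beta, the rule of thumb therefore ended near x = 1.36%, where z = 94.0%. Above that border, the left-handed product is close to half of one minus x, in terms of the whole racemate. My reckoning stopped there: it tied z to x and set the ceiling at half, but it gave no clock, so I committed to no yield at 3.0 min.

The forecast named beta as highest, with 30.1% for beta and 21.6% for alpha. Its grounds included this: “Solid never runs out”.

The simulation gave beta as highest, with 30.1% for beta and 21.6% for alpha, as forecast.

At 3.00 min, beta had x = 40%, above the border. The neighbouring flask was beta left until 12 min, and there x was 0.10%, below the border. The same reckoning with s = 69.0 gave z = 90.5%, and the flask held 90% of its right-handed substrate. Its left-handed product stood at 49.9% of the racemate, and its right-handed product had reached 4.75%.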